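We cannot give the target one fixed rate constant: its rate goes with the free catalyst, and starting material, second substrate and reagent each act on how much of that catalyst stands free.

    starting material + free catalyst ⇌ catalyst intermediate A (K1 = 940 M⁻¹, k1 = 790 M⁻¹ s⁻¹)
    reagent + catalyst intermediate A → free catalyst + target (k2 = 250 M⁻¹ s⁻¹)
    second substrate + free catalyst ⇌ catalyst intermediate B (K3 = 22 M⁻¹, k3 = 900 M⁻¹ s⁻¹)
    reagent + catalyst intermediate B → free catalyst + second product (k4 = 1800 M⁻¹ s⁻¹)
    starting material ⇌ dormant form (K5 = 3.0, k5 = 0.20 s⁻¹)

in all of them: starting material 10 mM; reagent 3.00 equiv; free catalyst 1.5 mol%
- larch: second substrate 2.00 equiv; a single well-mixed tank run continuously and read at steady state, 60.0 s in it on average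
- cedar: second substrate 2.00 equiv; a single well-mixed tank run continuously and read at steady state, 12 s in it on average
- elm: second substrate 2.00 equiv (fed, over 12.0 s); a stirred flask in which second substrate is dosed at a steady rate over 12.0 s without added volume, worked up at 12 s; time 12 s
- alder: second substrate 2.00 equiv; a closed flask charged with all of it at once and left for 12 s; time 12 s

* the set-up with the highest amount of target at the outlet or at the end, in percent of the starting material put in ("none" if the first two lie within 2 percentage points) (larch / cedar / elm / alder / none)
* amount of target at the outlet or at the end, in percent of the starting material put in, larch
* amount of target at the outlet or at the end, in percent of the starting material put in, cedar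
* amount of target at the outlet or at the end, in percent of the starting material put in, elm
* amount of target at the outlet or at the end, in percent of the starting material put in, alder

- the stated concentrations are those of everything mixed, before any reaction; amounts are the same in each set-up
- the feed brings no volume worth counting
- run time (elm): 12 s

Write S for starting material, D for dormant form and c for free catalyst. As charged, catalyst intermediate A has a half-life of 0.092 s by step 2 and catalyst intermediate B one of 0.013 s by step 4, both far shorter than the 3.5 s of S going forward to D. So we treat both as quasi-steady: each stands at c times its formation rate per unit of c, divided by its total removal rate.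

These ratios move during a run, so we replace the curves by a mean. For the mean S we take a quarter of its charge, 2.50 mM, its equilibrium share against D. For the mean reagent and second substrate we guess 20.0 mM and 13.3 mM. Intermediate A then decays at 5.84 s⁻¹ and stands at 0.338 of c, while intermediate B stands at 0.156 of c. Of the 0.150 mM of catalyst, the balance leaves c at 0.100 mM.

The turnover constant κ, the rate of target formation divided by S, a pseudo-first-order constant, comes to 0.0679 s⁻¹.

In a tank of mean residence time τ, D/S is the forward constant of the dormant step over its back constant plus the reciprocal of τ: 1.33 in cedar and 2.40 in larch. Target is κτS, so the balance over S, D and target gives a yield of κτ over one plus D/S plus κτ. That is 25.9% for cedar and 54.5% for larch.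

To check the error of the mean, κ at the charge itself is 0.0499 s⁻¹, which moves cedar down to 20.4%.

For alder we let S relax toward its share at 0.267 s⁻¹ and deliberately drop the loss to turnover, which gives a high figure of 38.7%. For elm we take the mean second substrate as half of our guess, which lifts this figure to 40.8%. Both are lower than larch, so we pick larch.

The forecast also names larch, with 53.8% for larch, 25% for cedar, 29.8% for elm and 28.2% for alder, saying “The long residence time makes larch best”.

The simulation gives larch as best, with 53.5% for larch, 24.8% for cedar, 30.4% for elm and 28.2% for alder.

Cedar's tank stands at 3.21 mM of S, and its target divided by this and the residence time reads κ as 0.0643 s⁻¹, slower than the 0.20 s⁻¹ at which S goes forward to D. With our 0.0679 s⁻¹, cedar at ten times the residence time has D/S of 2.67 and a reckoned yield of 69.0%, and that run stands at 67.2%.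

The numbers are assumed; what happens was integrated by code.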